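## Structural features

The target is a single benzene ring with four substituents in a 1,2,3,5 pattern: acetoxy on C1, methoxy on C2, hydroxyl on C4 and an unbranched n-pentadecyl chain on C6, with hydrogen on C3 and C5. The oxygens on C1 and C4 are para, so the core is a hydroquinone whose two oxygens are in different states: O1 is acetylated and O4 is a free phenol. The acetate sits on the more crowded oxygen, between the methoxy group and the C15 chain, whereas the unhindered oxygen between two ring hydrogens is free. Direct mono-acylation of the parent hydroquinone would favour the opposite isomer. There is no stereocentre and no second ring, and the chain is joined by one C(sp2)–C(sp3) bond. The fragile groups are the aryl acetate (bases, nucleophiles, acyl transfer between molecules to the free phenol) and the electron-rich hydroquinone mono-ester (oxidation to the quinone). The real difficulty is regiochemical: three different oxygen substituents and a chain on one ring, with a contra-steric acetate/phenol distinction. The key step exploits the fact that ring atoms C4(OH)–C3(H)–C2(OMe)–C1(OAc) map onto the four carbons of a cyclobutenone (carbonyl carbon, vinylic CH, methoxy-bearing carbon, acetoxy-bearing quaternary carbon), while C6 and C5 map onto a 1,1-disubstituted alkene on that quaternary carbon. O4 then arises from a ketene carbonyl as the free phenol, and O1 is a carbinol oxygen that already carries the acetyl group.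

## Logic of the disconnections

In one sentence, the benzene ring of 13 is made by thermal electrocyclic ring expansion of 10.

13 to 10 (through 12 and 11): the arene bond C4–C5 is cut and the para carbons C1 and C4 are joined, which contracts the benzene ring to a cyclobutenone bearing an exocyclic alkene. The cut is made here because the four contiguous ring atoms C4, C3, C2, C1 and both oxygens then lie in one four-carbon unit in which the oxygens are different by constitution (ketone against esterified carbinol). The gain is that the whole arene, its substitution pattern and the acetate/phenol distinction come from one isomerisation. The forward step demands outward rotation of the acetoxy group in the ring opening, and a neutral medium in which the acetyl group stays on its oxygen.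

10 to 7 and 4 (through 9 and 8): the O–acetyl bond and the bond between the carbinol carbon and the alkene carbon are cut. The carbinol carbon is a former ketone carbonyl, so the cut gives a four-carbon dione and a C17 alkenyl halide. The forward step demands 1,2-addition at the ketone next to the methoxy-bearing carbon and not at the vinylogous ester carbonyl, no proton abstraction from the ring CH, and capture of a crowded tertiary alkoxide.

4 to 1 and 2 (through 3): the allylic C3–C4 bond of the C17 chain is cut. This gives a commercial C14 bromide and a commercial 2-bromoallyl unit. The forward step demands substitution at the allylic bromide only, with the vinylic bromide untouched.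

7 to 5 (through 6): the ring C–H of 7 is traced back to a C–OMe of 5, a retro reduction and carbonyl transposition. The gain is a commercial, symmetrical four-carbon starting material that already holds all ring oxygens. The forward step demands mono-reduction and a rearrangement that leaves the remaining vinylogous ester intact.

## Other disconnections considered

Alternative 1: the first idea keeps the arene and cuts the C6–chain bond and the C4–O bond. 5-Bromovanillin A1 would be coupled with a pentadecylborane (B-alkyl Suzuki coupling, Pd(dppf)Cl2) to 4-hydroxy-3-methoxy-5-pentadecylbenzaldehyde A2, and acetylated to 4-formyl-2-methoxy-6-pentadecylphenyl acetate A3. The forward key step is a Baeyer–Villiger oxidation of A3 to 4-(formyloxy)-2-methoxy-6-pentadecylphenyl acetate A4, followed by selective formate cleavage to 13. The chosen plan is preferred for three reasons. The aryl group of A3 has only an acetoxy donor para to the aldehyde, so aryl migration competes with oxidation to the benzoic acid. The last step distinguishes two aryl esters on one ring only by rate, with acyl scrambling possible. The sequence is also longer (four steps plus preparation of the borane), whereas in the chosen plan the two oxygens differ by constitution from the start.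

Alternative 2: a Dötz benzannulation cuts the ring into an alkyne, a carbonyl ligand and an alkenylcarbene. Heptadec-1-yne A5 and pentacarbonyl[(2E)-1-(benzyloxy)-3-methoxyprop-2-en-1-ylidene]chromium A6 (a Fischer carbene complex of zerovalent chromium), heated with acetic anhydride and triethylamine, would give 4-(benzyloxy)-2-methoxy-6-pentadecylphenyl acetate A7. Hydrogenolysis would then give 13. The regiochemistry is right, since the chain ends up next to the oxygen derived from CO. However, A6 is a push-pull carbene: the 3-methoxy group donates into the carbene carbon, which retards CO loss and alkyne insertion and favours five-membered products formed without CO insertion. The complex needs several steps to make, chromium is stoichiometric, and a deprotection is added.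

Alternative 3: a Danheiser benzannulation cuts the ring into a cyclobutenone and an ynol ether. 4-Oxo-2-pentadecylcyclobut-1-en-1-yl acetate A8 would open to a vinylketene and add methoxyethyne A9 in a (2+2) cycloaddition. That adduct is 10 itself, formed in the flask, and it would go on to 13. The alternative therefore shares the last events of the chosen plan but reaches 10 by a harder path. A8 is the enol acetate of a cyclobutane-1,2-dione, a class prone to ring contraction, and would need a multi-step synthesis. A9 is volatile, unstable and not a shelf reagent. The chosen plan reaches 10 by a simple carbonyl addition to a squarate-derived dione.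

Key step: step 4

Remark on the chemistry: the target is achiral. Compounds 6, 9 and 10 each carry one stereocentre, are formed and used as racemates, and that centre is erased in step 4.

## Route

Step 1
Reactants: 1 1-bromotetradecane; 2 2,3-dibromoprop-1-ene
Product: 4 2-bromoheptadec-1-ene, via tetradecylmagnesium bromide 3 (not isolated)
Conditions: Mg, THF, 45 °C; then 2 (1.3 equiv), CuI (5 mol %), THF, −20 °C → rt
Reagents that add atoms: none
Why: Grignard formation followed by copper-catalysed allylic substitution on the 2-bromoallyl bromide; direct and allyl-transposed attack give the same constitution, and the vinylic C–Br bond is inert under these conditions.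

Step 2
Reactants: 5 dimethyl squarate (3,4-dimethoxycyclobut-3-ene-1,2-dione)
Product: 7 3-methoxycyclobut-3-ene-1,2-dione, via racemic 4-hydroxy-2,3-dimethoxycyclobut-2-en-1-one 6 (not isolated)
Conditions: LiAlH(OtBu)3 (1.05 equiv), THF, −20 → 0 °C; then 6 M aq HCl, 0 °C → rt
Reagents that add atoms: water, O
Why: The bulky, mild hydride should stop at 1,2-mono-reduction of one squarate carbonyl; acid then ionises the carbinol C–OH, water adds to the methoxy-stabilised cation and methanol is lost (the standard acid-mediated carbonyl transposition of squarate adducts), so the hydride-bearing carbon becomes the ring CH and the new carbonyl oxygen comes from water.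

Step 3
Reactants: 4 2-bromoheptadec-1-ene; 7 3-methoxycyclobut-3-ene-1,2-dione
Product: 10 racemic 1-(heptadec-1-en-2-yl)-2-methoxy-4-oxocyclobut-2-en-1-yl acetate, via heptadec-1-en-2-yllithium 8 (not isolated), via lithium 1-(heptadec-1-en-2-yl)-2-methoxy-4-oxocyclobut-2-en-1-olate 9 (not isolated)
Conditions: 4, t-BuLi (2.0 equiv), Et2O, −78 °C; cannulated into 7 (1.1 equiv), THF, −78 °C; then Ac2O (1.5 equiv), −78 → 0 °C; chromatography on Et3N-deactivated silica
Reagents that add atoms: acetic anhydride, CC(=O)OC(C)=O
Why: Bromine–lithium exchange (the second equivalent of t-BuLi destroys the tert-butyl bromide formed) gives 8, which should add 1,2 to the ketone next to the methoxy-bearing carbon, because the other carbonyl is deactivated as a vinylogous ester; the tertiary lithium alkoxide 9 is then O-acetylated in the flask. The new quaternary stereocentre forms as a racemate.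

Step 4
Reactants: 10 racemic 1-(heptadec-1-en-2-yl)-2-methoxy-4-oxocyclobut-2-en-1-yl acetate
Product: 13 4-hydroxy-2-methoxy-6-pentadecylphenyl acetate (target), via (3Z)-3-methoxy-5-methylidene-1-oxoicosa-1,3-dien-4-yl acetate 11 (not isolated), via 6-methoxy-4-oxo-2-pentadecylcyclohexa-1,5-dien-1-yl acetate 12 (not isolated)
Conditions: PhMe (0.02 M, degassed), 110 °C, Ar
Reagents that add atoms: none
Why: Thermal conrotatory 4π electrocyclic opening of the bond between the carbonyl carbon and the acetoxy-bearing carbon of the cyclobutenone gives dienylketene 11; its ketene carbon and the terminal CH2 of the alkene then close to 12, and enolisation of 12 gives the arene. The closest known reaction type is the thermal ring expansion of 4-alkenyl- and 4-aryl-cyclobut-2-enones bearing a 4-hydroxy, 4-alkoxy or 4-silyloxy group to hydroquinones and their mono-protected forms (Moore-type ring expansion). The six-membered carbocycle is closed by a thermal disrotatory 6π electrocyclisation that forms the bond between the former ketene carbon (arene C4) and the alkene terminus (arene C5). No stereocentre is created, and the one in 10 becomes sp2. The step needs outward rotation of the acetoxy group so that the alkenyl group turns inward (3Z geometry of 11); this is secured by the lone-pair donor oxygen on the breaking carbon and by the reversibility of the opening, since a ketene of the wrong geometry can only re-close to 10. The constitution is fixed by connectivity: the ketene oxygen becomes the free phenol on C4, the carbinol oxygen keeps its acetyl group on C1, and their para relationship rules out an intramolecular acyl shift. High dilution and a neutral, oxygen-free medium should suppress ketene dimerisation, acyl transfer between molecules and oxidation to the quinone.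

## Compound list

1 | 1-bromotetradecane | CCCCCCCCCCCCCCBr | starting material
2 | 2,3-dibromoprop-1-ene | C=C(Br)CBr | starting material
3 | tetradecylmagnesium bromide | CCCCCCCCCCCCCC[Mg]Br | intermediate
4 | 2-bromoheptadec-1-ene | C=C(Br)CCCCCCCCCCCCCCC | intermediate
5 | dimethyl squarate (3,4-dimethoxycyclobut-3-ene-1,2-dione) | COC1=C(OC)C(=O)C1=O | starting material
6 | racemic 4-hydroxy-2,3-dimethoxycyclobut-2-en-1-one | COC1=C(OC)C(O)C1=O | intermediate
7 | 3-methoxycyclobut-3-ene-1,2-dione | COC1=CC(=O)C1=O | intermediate
8 | heptadec-1-en-2-yllithium | [Li]C(=C)CCCCCCCCCCCCCCC | intermediate
9 | racemic lithium 1-(heptadec-1-en-2-yl)-2-methoxy-4-oxocyclobut-2-en-1-olate | [Li+].CCCCCCCCCCCCCCCC(=C)C1([O-])C(OC)=CC1=O | intermediate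
10 | racemic 1-(heptadec-1-en-2-yl)-2-methoxy-4-oxocyclobut-2-en-1-yl acetate | CCCCCCCCCCCCCCCC(=C)C1(OC(C)=O)C(OC)=CC1=O | intermediate
11 | (3Z)-3-methoxy-5-methylidene-1-oxoicosa-1,3-dien-4-yl acetate | CCCCCCCCCCCCCCCC(=C)/C(OC(C)=O)=C(OC)\C=C=O | intermediate
12 | 6-methoxy-4-oxo-2-pentadecylcyclohexa-1,5-dien-1-yl acetate | CCCCCCCCCCCCCCCC1=C(OC(C)=O)C(OC)=CC(=O)C1 | intermediate
13 | 4-hydroxy-2-methoxy-6-pentadecylphenyl acetate | CCCCCCCCCCCCCCCc1cc(O)cc(OC)c1OC(C)=O | target

## Step count and risks

Total step count: 4. Longest linear sequence: 3 steps (step 1, step 3, step 4 from 1; or step 2, step 3, step 4 from 5).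

Step 4 (key step). Acetoxy is a weaker donor than hydroxy or alkoxy, so part of the ring opening may go with inward rotation of the acetoxy group and slow the productive path. The longer heating then needed may allow acyl transfer between molecules, from the acetate of one product molecule to the phenol of another, which would scramble the position of the acetyl group. The fallback sets out from 10 and moves the oxygen differentiation from the ring construction to steric discrimination on the finished arene. The thermolysis is driven to full conversion in p-xylene and the crude mixture is acetylated exhaustively in the same flask (Ac2O, pyridine, DMAP). The target, any acyl-shifted isomer and any free hydroquinone then converge on 2-methoxy-6-pentadecyl-1,4-phenylene diacetate F1. The exposed acetate of F1, on the oxygen between two ring hydrogens, is removed by aminolysis with one equivalent of pyrrolidine in CH2Cl2 at 0 °C. The acetate between the methoxy group and the chain is shielded by two ortho substituents and should remain, so the sequence comes back to the route at 13.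

Step 3. Proton transfer from the ring CH of 7 to 8, or attack at the vinylogous ester carbonyl, would lower the site selectivity of the addition. Capture of the crowded alkoxide by acetic anhydride may be incomplete, the four-membered ring may cleave if the alkoxide warms before capture, and the tertiary allylic acetate may ionise on acidic silica. The fallback sets out from 9 and gives up 10 altogether. The alkoxide is quenched with aqueous NH4Cl at −78 °C and racemic 4-(heptadec-1-en-2-yl)-4-hydroxy-3-methoxycyclobut-2-en-1-one F2 is isolated. F2 is heated in degassed toluene, the best-precedented form of the ring expansion, to give 2-methoxy-6-pentadecylbenzene-1,4-diol F3. F3 is acetylated on both oxygens to the diacetate F1 and then treated with pyrrolidine as in the fallback to step 4, which comes back to the route at 13. If only the addition is at fault, transmetalation of 8 with CeCl3 before the addition is a lesser measure that lowers the basicity of the nucleophile.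

Step 2. Over-reduction by the hydride, hydrolysis of the remaining vinylogous ester during the aqueous acid rearrangement, and loss of the small, polar product 7 on isolation are the likely problems. The fallback sets out from 5 and turns the hydrolysis into the route. Reduction to 6 is done as before, and the hydrolysis is pushed to completion with aqueous HCl to give 3-hydroxycyclobut-3-ene-1,2-dione F4 (semisquaric acid), which is isolated by evaporation. F4 is re-esterified with trimethyl orthoformate in methanol at reflux; its two oxygens are equivalent in the anion, so only one ester can form. This comes back to the route at 7.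

## Further compounds

F1 | step 4 | 2-methoxy-6-pentadecyl-1,4-phenylene diacetate | CCCCCCCCCCCCCCCc1cc(OC(C)=O)cc(OC)c1OC(C)=O
F2 | step 3 | racemic 4-(heptadec-1-en-2-yl)-4-hydroxy-3-methoxycyclobut-2-en-1-one | CCCCCCCCCCCCCCCC(=C)C1(O)C(OC)=CC1=O
F3 | step 3 | 2-methoxy-6-pentadecylbenzene-1,4-diol | CCCCCCCCCCCCCCCc1cc(O)cc(OC)c1O
F4 | step 2 | 3-hydroxycyclobut-3-ene-1,2-dione (semisquaric acid) | OC1=CC(=O)C1=O
A1 | alternative 1 | 5-bromovanillin (3-bromo-4-hydroxy-5-methoxybenzaldehyde) | COc1cc(C=O)cc(Br)c1O
A2 | alternative 1 | 4-hydroxy-3-methoxy-5-pentadecylbenzaldehyde | CCCCCCCCCCCCCCCc1cc(C=O)cc(OC)c1O
A3 | alternative 1 | 4-formyl-2-methoxy-6-pentadecylphenyl acetate | CCCCCCCCCCCCCCCc1cc(C=O)cc(OC)c1OC(C)=O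
A4 | alternative 1 | 4-(formyloxy)-2-methoxy-6-pentadecylphenyl acetate | CCCCCCCCCCCCCCCc1cc(OC=O)cc(OC)c1OC(C)=O
A5 | alternative 2 | heptadec-1-yne | CCCCCCCCCCCCCCCC#C
A6 | alternative 2 | pentacarbonyl[(2E)-1-(benzyloxy)-3-methoxyprop-2-en-1-ylidene]chromium | CO/C=C/C(OCc1ccccc1)=[Cr].[C-]#[O+].[C-]#[O+].[C-]#[O+].[C-]#[O+].[C-]#[O+]
A7 | alternative 2 | 4-(benzyloxy)-2-methoxy-6-pentadecylphenyl acetate | CCCCCCCCCCCCCCCc1cc(OCc2ccccc2)cc(OC)c1OC(C)=O
A8 | alternative 3 | 4-oxo-2-pentadecylcyclobut-1-en-1-yl acetate | CCCCCCCCCCCCCCCC1=C(OC(C)=O)C(=O)C1
A9 | alternative 3 | methoxyethyne | COC#C
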